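**Retrosynthetic overview**
- The last step closes both rings at once. An open-chain (Z)-vinyl iodide / (Z)-type 2-en-4-ynoic acid is cyclised by palladium, which forms C6–O (butenolide) and C4–C5 (ten-membered carbocycle) together and sets 5E and 3Z.
- The seco acid comes from a C8/C10/C2 triol chain. C2 is set by CBS reduction, C10–C1 by a chelate-controlled aldol with a β-iodoenone, and C8–C9 by a catalytic asymmetric acetone aldol.
- The tetrasubstituted C7=C11 alkene comes from a chlorocarbonylative β-lactonisation of an alkynol followed by Sonogashira coupling. All palladium coupling is finished before the vinyl iodide enters.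
- Ring order: only a temporary oxetanone template (steps 2–4) exists before the end. The butenolide and the carbocycle form simultaneously in step 13.

Assumption (atom labels, germacrane numbering): ring C1–C10; C2 bears OAc; C3=C4(CH3); C5=C6(O); C7=C11; C8 bears the methacrylate; C10 bears CH3 and OH; C12 is the lactone C=O; C13 is CH2OH. The target is 2S,8R,10S,3Z,5E.

**Step 1**
Reactants: 1 3,3-diethoxyprop-1-yne
Product: 3 4,4-diethoxybut-2-yn-1-ol, via lithium acetylide 2 (not isolated)
Conditions: n-BuLi, THF, −78 °C; (CH2O)n, −78 → 23 °C; H2O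
Reagents that add atoms: formaldehyde (as paraformaldehyde), C=O
Why: Acetylide addition to formaldehyde (alkyne hydroxymethylation) is routine, and the acetal is inert to n-BuLi.

**Step 2**
Reactants: 3 4,4-diethoxybut-2-yn-1-ol
Product: 4 (Z)-3-(1-chloro-2,2-diethoxyethylidene)oxetan-2-one
Conditions: PdCl2 (10 mol %), CuCl2 (3 equiv), CO (20 bar), propylene oxide (2 equiv), THF, 30 °C
Reagents that add atoms: carbon monoxide, [C-]#[O+]; CuCl2, Cl[Cu]Cl
Why: In this chlorocarbonylative lactonisation of a 2-alkyn-1-ol, syn chloropalladation puts Cl on C7 and Pd on C11, and CO insertion with capture by the propargylic OH gives the (Z)-α-chloroalkylidene-β-lactone, so one step fixes the C7=C11 geometry (halide cis to C12) and tells C13 apart from C8.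

**Step 3**
Reactants: 4 (Z)-3-(1-chloro-2,2-diethoxyethylidene)oxetan-2-one; 5 (triisopropylsilyl)acetylene
Product: 6 (E)-3-[1,1-diethoxy-4-(triisopropylsilyl)but-3-yn-2-ylidene]oxetan-2-one
Conditions: PdCl2(PPh3)2 (5 mol %), CuI (10 mol %), Et3N, THF, 40 °C
Reagents that add atoms: none
Why: Sonogashira coupling of the activated (vinylogous acyl) chloride proceeds with retention, so the alkyne (C5≡C6) ends up cis to the C12 carbonyl.

**Step 4**
Reactants: 6 (E)-3-[1,1-diethoxy-4-(triisopropylsilyl)but-3-yn-2-ylidene]oxetan-2-one; 7 2-(trimethylsilyl)ethanol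
Product: 10 2-(trimethylsilyl)ethyl (2E)-2-[(tert-butyldimethylsilyloxy)methyl]-3-(diethoxymethyl)-5-(triisopropylsilyl)pent-2-en-4-ynoate, via lithium 2-(trimethylsilyl)ethoxide 8 (not isolated), via lithium allyl alkoxide 9 (not isolated)
Conditions: 7, n-BuLi, THF, −78 °C; 6, −78 °C; TBSCl, −78 → 23 °C
Reagents that add atoms: tert-butyldimethylsilyl chloride, CC(C)(C)[Si](C)(C)Cl
Why: Acyl–oxygen cleavage of the strained β-lactone by a hard alkoxide (transesterification) releases the C13 alkoxide, which is silylated in the same flask without touching the alkene geometry.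

**Step 5**
Reactants: 10 the silyl-protected acetal ester
Product: 12 2-(trimethylsilyl)ethyl (2E)-2-[(tert-butyldimethylsilyloxy)methyl]-3-formyl-5-(triisopropylsilyl)pent-2-en-4-ynoate, via lutidinium salt 11 (not isolated)
Conditions: TESOTf, 2,6-lutidine, CH2Cl2, 0 °C; H2O
Reagents that add atoms: water, O
Why: Silyl triflate/lutidine deacetalisation, followed by hydrolysis of the α-alkoxypyridinium salt, frees the aldehyde under non-acidic conditions that spare the TBS ether, the silylethyl ester and the alkynylsilane.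

**Step 6**
Reactants: 12 the enynoate aldehyde; 13 2-methoxypropene
Product: 15 2-(trimethylsilyl)ethyl (2E)-2-[(tert-butyldimethylsilyloxy)methyl]-3-[(1R)-1-hydroxy-3-oxobutyl]-5-(triisopropylsilyl)pent-2-en-4-ynoate, via methyl enol ether 14 (not isolated)
Conditions: Ti(OiPr)4 (10 mol %), 2-[(3-bromo-5-tert-butyl-2-hydroxybenzylidene)amino]-2'-hydroxy-1,1'-binaphthyl (10 mol %, antipode chosen for Re-face attack), 3,5-di-tert-butylsalicylic acid (10 mol %), 2,6-di-tert-butyl-4-methylpyridine, neat 13, 0 → 23 °C; 2 N HCl, Et2O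
Reagents that add atoms: water, O
Why: In this catalytic enantioselective acetone aldol (ene-type addition of 2-methoxypropene under a chiral titanium Lewis acid, then enol ether hydrolysis), the ligand blocks the Si face, so C9 adds to the Re face of the unsaturated aldehyde and sets 8R.

**Step 7**
Reactants: 16 pent-3-yn-2-one
Product: 17 (Z)-4-iodopent-3-en-2-one
Conditions: NaI, AcOH, 23 °C
Reagents that add atoms: sodium iodide, [Na+].[I-]
Why: Conjugate hydroiodination of an ynone is a net anti addition of HI and gives the (Z)-β-iodoenone, with iodine cis to the acyl group as required for 3Z.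

**Step 8**
Reactants: 15 the β-hydroxy methyl ketone; 17 (Z)-4-iodopent-3-en-2-one
Product: 19 2-(trimethylsilyl)ethyl (2E)-2-[(tert-butyldimethylsilyloxy)methyl]-3-[(1R,3R,6Z)-1,3-dihydroxy-7-iodo-3-methyl-5-oxooct-6-en-1-yl]-5-(triisopropylsilyl)pent-2-en-4-ynoate, via lithium dienolate 18 (not isolated)
Conditions: 17 (2.3 equiv), LDA, THF, −78 °C; 15, −78 °C, 1 h; AcOH, −78 °C
Reagents that add atoms: none
Why: In this aldol addition of the kinetic cross-conjugated enolate to the methyl ketone, the C8 lithium alkoxide chelates the C10 carbonyl (Cram–Reetz 1,3-chelate), so the C1 nucleophile attacks the face that leaves C10–OH anti to C8–O (the 10S arrangement of the target), and the cold quench prevents retro-aldol and oxa-Michael closure.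

**Step 9**
Reactants: 19 the aldol adduct
Product: 20 2-(trimethylsilyl)ethyl (2E)-2-[(tert-butyldimethylsilyloxy)methyl]-3-[(1R,3R,6Z)-3-hydroxy-7-iodo-3-methyl-1-(methacryloyloxy)-5-oxooct-6-en-1-yl]-5-(triisopropylsilyl)pent-2-en-4-ynoate
Conditions: methacrylic anhydride, Et3N, DMAP (cat.), CH2Cl2, 0 °C
Reagents that add atoms: methacrylic anhydride, C=C(C)C(=O)OC(=O)C(C)=C
Why: DMAP-catalysed acylation takes the only secondary hydroxyl (C8), because the tertiary C10–OH is inert at 0 °C.

**Step 10**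
Reactants: 20 the β-iodoenone methacrylate
Product: 21 2-(trimethylsilyl)ethyl (2E)-2-[(tert-butyldimethylsilyloxy)methyl]-3-[(1R,3S,5S,6Z)-3,5-dihydroxy-7-iodo-3-methyl-1-(methacryloyloxy)oct-6-en-1-yl]-5-(triisopropylsilyl)pent-2-en-4-ynoate
Conditions: (R)-2-methyl-CBS-oxazaborolidine (0.3 equiv), catecholborane (3 equiv), toluene, −78 °C; aq NaHCO3
Reagents that add atoms: none
Why: In this Corey–Bakshi–Shibata 1,2-reduction the iodoalkenyl group acts as the large substituent, so the (R)-catalyst delivers hydride to the Re face of C2 and sets 2S under reagent control, without touching esters or alkynes.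

**Step 11**
Reactants: 21 the allylic alcohol
Product: 22 2-(trimethylsilyl)ethyl (2E)-3-[(1R,3S,5S,6Z)-5-acetoxy-3-hydroxy-7-iodo-3-methyl-1-(methacryloyloxy)oct-6-en-1-yl]-2-[(tert-butyldimethylsilyloxy)methyl]-5-(triisopropylsilyl)pent-2-en-4-ynoate
Conditions: Ac2O, pyridine, DMAP (cat.), CH2Cl2, 0 → 23 °C
Reagents that add atoms: acetic anhydride, CC(=O)OC(C)=O
Why: Acetylation is selective because C2–OH is the only non-tertiary free hydroxyl.

**Step 12**
Reactants: 22 the fully protected seco ester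
Product: 23 (2E)-3-[(1R,3S,5S,6Z)-5-acetoxy-3-hydroxy-7-iodo-3-methyl-1-(methacryloyloxy)oct-6-en-1-yl]-2-(hydroxymethyl)pent-2-en-4-ynoic acid
Conditions: TBAF/AcOH (1:1, 6 equiv), THF, 0 → 23 °C; pH 4 buffer
Reagents that add atoms: none
Why: Buffered fluoride removes all three silicon groups in one global desilylation (Si–C(sp) cleavage, Si–O cleavage, and β-silyl fragmentation of the silylethyl ester), and the buffer protects the acetate and the methacrylate.

**Step 13**
Reactants: 23 the seco acid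
Product: 26 (2S,8R,10S,3Z,5E)-2-acetoxy-10,13-dihydroxy-8-(methacryloyloxy)germacra-3,5,7(11)-trien-12,6-olide, via vinylpalladium iodide 24 (not isolated), via divinylpalladacycle 25 (not isolated)
Conditions: Pd2(dba)3 (10 mol %), P(2-furyl)3 (40 mol %), K2CO3 (3 equiv), n-Bu4NCl (1 equiv), DMF, 45 °C, 23 added over 12 h (final 1 mM), no copper
Reagents that add atoms: none
Why: Proposed new method: this is a macrocyclic variant of the coupling–cyclisation of organic halides with alkynoic acids (closest known reaction types: the intermolecular zerovalent-palladium-catalysed reaction of vinyl or aryl halides and triflates with 4-pentynoic and (Z)-2-en-4-ynoic acids, which gives (E)-ylidene lactones by trans oxypalladation, and macrocyclic Stille or Heck closures of vinyl iodides); zerovalent palladium inserts into C4–I (far faster than ionisation of the allylic acetate) to give 24, the electrophilic σ-vinyl divalent palladium binds the tethered terminal alkyne, the carboxylate held cis on C11 attacks C6 5-exo-dig anti to the metal, which closes the butenolide and gives the eleven-membered palladacycle 25 with Pd on C5 trans to the ring oxygen, and reductive elimination with retention at both sp2 carbons forms C4–C5 and the ten-membered ring, so 3Z comes from the iodide, 5E from the anti addition, and no stereocentre is touched; material that is only cycloisomerised to the γ-methylene butenolide can still reach 26 by intramolecular Heck reaction in the same flask.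

**Compound list**
1 | 3,3-diethoxyprop-1-yne | C#CC(OCC)OCC | starting material
2 | lithium 3,3-diethoxyprop-1-yn-1-ide | [Li]C#CC(OCC)OCC | intermediate
3 | 4,4-diethoxybut-2-yn-1-ol | OCC#CC(OCC)OCC | intermediate
4 | (Z)-3-(1-chloro-2,2-diethoxyethylidene)oxetan-2-one | CCOC(OCC)/C(Cl)=C1\COC1=O | intermediate
5 | (triisopropylsilyl)acetylene | C#C[Si](C(C)C)(C(C)C)C(C)C | starting material
6 | (E)-3-[1,1-diethoxy-4-(triisopropylsilyl)but-3-yn-2-ylidene]oxetan-2-one | CCOC(OCC)/C(C#C[Si](C(C)C)(C(C)C)C(C)C)=C1\COC1=O | intermediate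
7 | 2-(trimethylsilyl)ethanol | OCC[Si](C)(C)C | starting material
8 | lithium 2-(trimethylsilyl)ethoxide | [Li]OCC[Si](C)(C)C | intermediate
9 | lithium alkoxide of 2-(trimethylsilyl)ethyl (2E)-3-(diethoxymethyl)-2-(hydroxymethyl)-5-(triisopropylsilyl)pent-2-en-4-ynoate | CCOC(OCC)/C(C#C[Si](C(C)C)(C(C)C)C(C)C)=C(\CO[Li])C(=O)OCC[Si](C)(C)C | intermediate
10 | 2-(trimethylsilyl)ethyl (2E)-2-[(tert-butyldimethylsilyloxy)methyl]-3-(diethoxymethyl)-5-(triisopropylsilyl)pent-2-en-4-ynoate | CCOC(OCC)/C(C#C[Si](C(C)C)(C(C)C)C(C)C)=C(\CO[Si](C)(C)C(C)(C)C)C(=O)OCC[Si](C)(C)C | intermediate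
11 | α-ethoxy-2,6-lutidinium triflate derived from 10 (new centre unassigned) | CCOC([n+]1c(C)cccc1C)/C(C#C[Si](C(C)C)(C(C)C)C(C)C)=C(\CO[Si](C)(C)C(C)(C)C)C(=O)OCC[Si](C)(C)C.[O-]S(=O)(=O)C(F)(F)F | intermediate
12 | 2-(trimethylsilyl)ethyl (2E)-2-[(tert-butyldimethylsilyloxy)methyl]-3-formyl-5-(triisopropylsilyl)pent-2-en-4-ynoate | O=C/C(C#C[Si](C(C)C)(C(C)C)C(C)C)=C(\CO[Si](C)(C)C(C)(C)C)C(=O)OCC[Si](C)(C)C | intermediate
13 | 2-methoxypropene | C=C(C)OC | starting material
14 | (1R)-1-hydroxy-3-methoxybut-3-enyl adduct (methyl enol ether of 15) | C=C(OC)C[C@@H](O)/C(C#C[Si](C(C)C)(C(C)C)C(C)C)=C(\CO[Si](C)(C)C(C)(C)C)C(=O)OCC[Si](C)(C)C | intermediate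
15 | 2-(trimethylsilyl)ethyl (2E)-2-[(tert-butyldimethylsilyloxy)methyl]-3-[(1R)-1-hydroxy-3-oxobutyl]-5-(triisopropylsilyl)pent-2-en-4-ynoate | CC(=O)C[C@@H](O)/C(C#C[Si](C(C)C)(C(C)C)C(C)C)=C(\CO[Si](C)(C)C(C)(C)C)C(=O)OCC[Si](C)(C)C | intermediate
16 | pent-3-yn-2-one | CC#CC(C)=O | starting material
17 | (Z)-4-iodopent-3-en-2-one | CC(=O)/C=C(\I)C | intermediate
18 | lithium (Z)-4-iodopenta-1,3-dien-2-olate | [Li]OC(=C)/C=C(\I)C | intermediate
19 | aldol adduct, side chain (1R,3R,6Z)-1,3-dihydroxy-7-iodo-3-methyl-5-oxooct-6-en-1-yl | C/C(I)=C/C(=O)C[C@](C)(O)C[C@@H](O)/C(C#C[Si](C(C)C)(C(C)C)C(C)C)=C(\CO[Si](C)(C)C(C)(C)C)C(=O)OCC[Si](C)(C)C | intermediate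
20 | C8 methacrylate, side chain (1R,3R,6Z)-3-hydroxy-7-iodo-3-methyl-1-(methacryloyloxy)-5-oxooct-6-en-1-yl | C/C(I)=C/C(=O)C[C@](C)(O)C[C@@H](OC(=O)C(C)=C)/C(C#C[Si](C(C)C)(C(C)C)C(C)C)=C(\CO[Si](C)(C)C(C)(C)C)C(=O)OCC[Si](C)(C)C | intermediate
21 | C2 alcohol, side chain (1R,3S,5S,6Z)-3,5-dihydroxy-7-iodo-3-methyl-1-(methacryloyloxy)oct-6-en-1-yl | C/C(I)=C/[C@@H](O)C[C@](C)(O)C[C@@H](OC(=O)C(C)=C)/C(C#C[Si](C(C)C)(C(C)C)C(C)C)=C(\CO[Si](C)(C)C(C)(C)C)C(=O)OCC[Si](C)(C)C | intermediate
22 | C2 acetate, side chain (1R,3S,5S,6Z)-5-acetoxy-3-hydroxy-7-iodo-3-methyl-1-(methacryloyloxy)oct-6-en-1-yl | C/C(I)=C/[C@@H](OC(C)=O)C[C@](C)(O)C[C@@H](OC(=O)C(C)=C)/C(C#C[Si](C(C)C)(C(C)C)C(C)C)=C(\CO[Si](C)(C)C(C)(C)C)C(=O)OCC[Si](C)(C)C | intermediate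
23 | (2E)-3-[(1R,3S,5S,6Z)-5-acetoxy-3-hydroxy-7-iodo-3-methyl-1-(methacryloyloxy)oct-6-en-1-yl]-2-(hydroxymethyl)pent-2-en-4-ynoic acid | C/C(I)=C/[C@@H](OC(C)=O)C[C@](C)(O)C[C@@H](OC(=O)C(C)=C)/C(C#C)=C(\CO)C(=O)O | intermediate
24 | C4 σ-vinylpalladium iodide of the potassium carboxylate of 23 (phosphines not drawn) | C/C([Pd]I)=C/[C@@H](OC(C)=O)C[C@](C)(O)C[C@@H](OC(=O)C(C)=C)/C(C#C)=C(\CO)C(=O)[O-].[K+] | intermediate
25 | eleven-membered C4,C5-divinylpalladacycle with closed butenolide (phosphines not drawn) | C/C1=C/[C@@H](OC(C)=O)C[C@](C)(O)C[C@@H](OC(=O)C(C)=C)C2=C(CO)C(=O)O/C2=C/[Pd]1 | intermediate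
26 | (2S,8R,10S,3Z,5E)-2-acetoxy-10,13-dihydroxy-8-(methacryloyloxy)germacra-3,5,7(11)-trien-12,6-olide (CNP0246543.1) | C=C(C)C(=O)O[C@@H]1C[C@@](C)(O)C[C@H](OC(C)=O)/C=C(C)\C=C2\OC(=O)C(CO)=C21 | target

**Step count and linear sequence**
- Total step count: 13.
- Longest linear sequence: 12 (steps 1–6 and 8–13). Step 7 is a one-step side branch.

**Steps most likely to fail**

**Step 13 (bicyclisation).**
- Risks are oligomerisation, Heck attack on the methacrylate, and ionisation of the dienyl acetate in the product.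
- The fallback sets out from 23 and closes the rings one after the other.
- AgNO3 (10 mol %, acetone, dark) cycloisomerises the enynoic acid 5-exo-dig to the γ-methylene butenolide iodide F7.
- A cationic intramolecular Heck macrocyclisation of F7 (Pd(OAc)2, P(o-tolyl)3, Ag2CO3, MeCN, 1 mM) attacks the exocyclic CH2. After β-hydride elimination within the ring it comes back to the route at 26.

**Step 2 (chlorocarbonylative β-lactonisation of a primary, acetal-bearing alkynol).**
- Risks are low conversion, acetal loss and regiochemical leakage.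
- The fallback sets out from 7 and builds the same alkene by stereodefined enol sulfonate chemistry instead.
- The lithium salt of 7 opens β-propiolactone at the acyl carbon to give 2-(trimethylsilyl)ethyl 3-hydroxypropanoate F1.
- TBSCl/imidazole then gives the silyl ether F2.
- Crossed Claisen condensation of the LDA enolate of F2 with ethyl diethoxyacetate gives the β-keto ester F3.
- Chelate-controlled tosylation of F3 (TsCl, N-methylimidazole, LiOH) gives the (Z)-enol tosylate F4.
- Sonogashira coupling of F4 with 5 (PdCl2(PPh3)2, CuI, Et3N) occurs with retention and comes back to the route at 10.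

**Step 8 (ketone–ketone aldol).**
- Risks are proton transfer, retro-aldol, modest diastereoselectivity, and closure to a dihydropyranone.
- The fallback sets out from 15 and replaces the reversible ketone enolate with an amide enolate, introducing the iodide afterwards.
- The lithium enolate of N-methoxy-N-methylacetamide (3 equiv, THF, −78 °C) adds irreversibly under the same 1,3-chelate control to give the β-hydroxy Weinreb amide F5.
- 1-Propynylmagnesium bromide (THF, −20 °C) then gives the ynone F6.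
- NaI/AcOH hydroiodinates only this unhindered ynone in the anti sense and comes back to the route at 19.

**Further compounds**
F1 | step 2 | 2-(trimethylsilyl)ethyl 3-hydroxypropanoate | OCCC(=O)OCC[Si](C)(C)C
F2 | step 2 | 2-(trimethylsilyl)ethyl 3-(tert-butyldimethylsilyloxy)propanoate | CC(C)(C)[Si](C)(C)OCCC(=O)OCC[Si](C)(C)C
F3 | step 2 | 2-(trimethylsilyl)ethyl 2-[(tert-butyldimethylsilyloxy)methyl]-4,4-diethoxy-3-oxobutanoate | CCOC(OCC)C(=O)C(CO[Si](C)(C)C(C)(C)C)C(=O)OCC[Si](C)(C)C
F4 | step 2 | 2-(trimethylsilyl)ethyl (2Z)-2-[(tert-butyldimethylsilyloxy)methyl]-4,4-diethoxy-3-(tosyloxy)but-2-enoate | CCOC(OCC)/C(OS(=O)(=O)c1ccc(C)cc1)=C(\CO[Si](C)(C)C(C)(C)C)C(=O)OCC[Si](C)(C)C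
F5 | step 8 | β-hydroxy Weinreb amide from 15 (C8 R, C10 configured as in 19) | CON(C)C(=O)C[C@](C)(O)C[C@@H](O)/C(C#C[Si](C(C)C)(C(C)C)C(C)C)=C(\CO[Si](C)(C)C(C)(C)C)C(=O)OCC[Si](C)(C)C
F6 | step 8 | β-hydroxy ynone (1,3-dihydroxy-3-methyl-5-oxooct-6-yn-1-yl side chain) | CC#CC(=O)C[C@](C)(O)C[C@@H](O)/C(C#C[Si](C(C)C)(C(C)C)C(C)C)=C(\CO[Si](C)(C)C(C)(C)C)C(=O)OCC[Si](C)(C)C
F7 | step 13 | γ-methylene butenolide vinyl iodide | C/C(I)=C/[C@@H](OC(C)=O)C[C@](C)(O)C[C@@H](OC(=O)C(C)=C)C1=C(CO)C(=O)OC1=C
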